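Time was the easy setting. In the green run, target read 63.5% at 50.0 min and 63.9% at 80.0 min, so by hand I expected nothing from the longer stay of 2.5 h.

| setting | green | grey | Tuesday's | Monday's |
|---|---|---|---|---|
| electrophile | 0.40 M | 0.40 M | 0.40 M | 0.40 M |
| nucleophile | 0.57 M | 0.82 M | 0.400 M | 0.520 M |
| free base | 0.32 M | 0.32 M | 0.320 M | 0.320 M |
| remark | run made earlier | run made earlier |  |  |
| time |  |  | 2.5 h | 2.5 h |

| run | time / min | electrophile / % | side product / % | target / % |
|---|---|---|---|---|
| green | 6.00 | 37.9 | 10.3 | 51.6 |
| green | 10.0 | 23.5 | 18.3 | 59.1 |
| green | 15.0 | 14.5 | 24.0 | 61.4 |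
| green | 20.0 | 9.1 | 27.4 | 63.3 |
| green | 30.0 | 5.0 | 32.3 | 64.1 |
| green | 50.0 | 1.0 | 35.6 | 63.5 |
| green | 80.0 | 0.5 | 36.7 | 63.9 |
| grey | 10.0 | 11.1 | 16.6 | 72.4 |
| grey | 20.0 | 2.5 | 21.0 | 75.9 |
| grey | 30.0 | 0 | 21.9 | 76.9 |
| grey | 40.0 | 0.9 | 23.1 | 76.6 |
| grey | 50.0 | 0 | 22.9 | 76.7 |
| grey | 60.0 | 0 | 24.2 | 77.6 |
| grey | 80.0 | 0 | 23.3 | 77.0 |

(standard deviation of a reading: 0.5 percentage points)

- in percentages every species weighs as the electrophile in it: one side product counts as two
- for acid set free the idle adduct is counted in
- steps under discussion: electrophile + nucleophile -> acid set free + target; nucleophile + acid set free <-> protonated nucleophile; acid set free + free base <-> salt of the base; electrophile + target -> side product; nucleophile <-> dormant form; nucleophile + acid set free <-> idle adduct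

* which of these there is most of at the end, counted by the electrophile in it, Tuesday's (electrophile / side product / target)
* which of these there is most of at the end, counted by the electrophile in it, Monday's (electrophile / side product / target)
* how much there is at the end of the one of these that leads, in percent of the electrophile charged: Tuesday's
* how much there is at the end of the one of these that leads, in percent of the electrophile charged: Monday's

The nucleophile charge was the other setting. I divided the rates by one another so that time dropped out: each nucleophile used makes one target, and each side-product step takes one more electrophile and one target. With n the nucleophile used, once the electrophile is gone,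

[target] = 2n − [electrophile charged].

Target ties the side product at 0.5 of the electrophile charged, so

n / [nucleophile charged] = 3[electrophile charged] / (4[nucleophile charged]):

Tuesday's 75.0%, Monday's 57.7%.

I carried this needed share, the part of the nucleophile charge that must be used before target leads.

By the last readings, green used 0.329 M, a share of 57.7%, and grey used 0.355 M, a share of 43.2%. A straight line through these shares gave:

Monday's: 60.6%, target 57.6%
Tuesday's: 67.6%, side product 64.9%

So I had target leading on Monday's and the side product on Tuesday's, the second figure being a long extrapolation.

The forecast named side product at 55% for Tuesday's, lower than my figure, and target at 59.5% for Monday's, higher than mine, adding “Without protonation it would be 52/48, so the lead is not certain”.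

Tuesday's ended with side product at 55.9%, Monday's with target at 58.9%. Through the rule, Tuesday's used 71.9% of its nucleophile, below the needed 75.0%, and Monday's 61.1%, above its 57.7%.

    electrophile + nucleophile → acid set free + target (k = 0.390 M⁻¹ min⁻¹)
    nucleophile + acid set free ⇌ protonated nucleophile, settled at all times (K = 6600 M⁻¹)
    acid set free + free base ⇌ salt of the base, settled at all times (K = 2.20 × 10⁵ M⁻¹)
    electrophile + target → side product (k = 0.129 M⁻¹ min⁻¹)
    nucleophile ⇌ dormant form (K = 2.44, k = 0.0290 min⁻¹)
    nucleophile + acid set free ⇌ idle adduct, settled at all times (K = 0.729 M⁻¹)

At 0.0548 h in Monday's, target was made 6.42 times faster than it was used up. The nucleophile's half-life by the first step was then 0.13 h, and at 2.50 h it was 26 d, with 0.012% of the electrophile left.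

The neighbour of Monday's with 0.10 M of electrophile needs a share of 14.4%, and its electrophile allows a share of 19.2% at most. That need is 0.0750 M of nucleophile, less than the 0.329 M green used on the same free base, so I expected target to lead. It ended with 91.3% target, a share used of 18.4%.

The readings are calculated with made-up constants, noise included.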